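**Strategy.** Everything rests on cutting the bromoaryl-bearing tetrahydrofuran ring of the furofuran (ring B: C1, C8H2, O7, C6, C5; 3,7-dioxabicyclo[3.3.0]octane numbering) across C8–C1 and O7–C6, which excises O7=C8H2 as formaldehyde. The remaining C6–C5–C1 unit has a benzylic C6 carrying a para-oxygenated aryl (donor) and a C1 alpha to the carbon that becomes C2 (acceptor), so it is hidden as an aryl cyclopropane fused to a lactone. A Lewis-acid formal [3+2] annulation of this cyclopropane with formaldehyde closes ring B in one operation and sets C6 by inversion. The lactone carbonyl then receives the second aryl ring, and a late Suzuki coupling at the aryl bromide joins the separately built (2R,3R)-dihydroflavonol.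

Key step: step 7

Remark 1: compounds 12, 17 and 19 are taken as catalogue chemicals.
Remark 2: in step 6 the (S,S)-ligand is assumed to deliver the (1S,5R,6R) enantiomer; if the sense of induction is the opposite, the (R,R)-ligand is used.

Step 1
Reactants: 1 5-bromovanillin
Product: 2 4-(benzyloxy)-3-bromo-5-methoxybenzaldehyde
Conditions: BnBr, K2CO3, DMF, 60 °C
Reagents that add atoms: benzyl bromide, BrCc1ccccc1
Why: Williamson ether synthesis on the phenoxide should protect the phenol as a benzyl ether that survives every later step up to the final hydrogenolysis.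

Step 2
Reactants: 2 4-(benzyloxy)-3-bromo-5-methoxybenzaldehyde
Product: 3 methyl (Z)-3-[4-(benzyloxy)-3-bromo-5-methoxyphenyl]prop-2-enoate
Conditions: (CF3CH2O)2P(O)CH2CO2Me, KN(SiMe3)2, 18-crown-6, THF, −78 °C
Reagents that add atoms: methyl bis(2,2,2-trifluoroethyl)phosphonoacetate, COC(=O)CP(=O)(OCC(F)(F)F)OCC(F)(F)F
Why: Still–Gennari variant of the Horner–Wadsworth–Emmons olefination, in which the electron-poor phosphonate makes elimination from the kinetic adduct faster than its equilibration, should give the Z-enoate needed to place the aryl group endo in step 6.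

Step 3
Reactants: 3 methyl (Z)-3-[4-(benzyloxy)-3-bromo-5-methoxyphenyl]prop-2-enoate
Product: 4 (Z)-3-[4-(benzyloxy)-3-bromo-5-methoxyphenyl]prop-2-en-1-ol
Conditions: i-Bu2AlH (2.2 equiv), CH2Cl2, −78 °C
Reagents that add atoms: none
Why: 1,2-reduction of the enoate by the aluminium hydride should give the allylic alcohol without touching the Z-alkene or the aryl bromide.

Step 4
Reactants: 4 (Z)-3-[4-(benzyloxy)-3-bromo-5-methoxyphenyl]prop-2-en-1-ol
Product: 5 (Z)-3-[4-(benzyloxy)-3-bromo-5-methoxyphenyl]prop-2-en-1-yl methyl malonate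
Conditions: ClC(O)CH2CO2Me, pyridine, CH2Cl2, 0 °C
Reagents that add atoms: methyl malonyl chloride, COC(=O)CC(Cl)=O
Why: O-acylation of the primary allylic alcohol by the acid chloride should install the malonate that becomes the two acceptor groups of the cyclopropane.

Step 5
Reactants: 5 (Z)-3-[4-(benzyloxy)-3-bromo-5-methoxyphenyl]prop-2-en-1-yl methyl malonate
Product: 6 (Z)-3-[4-(benzyloxy)-3-bromo-5-methoxyphenyl]prop-2-en-1-yl methyl 2-diazomalonate
Conditions: 4-acetamidobenzenesulfonyl azide, Et3N, MeCN, rt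
Reagents that add atoms: 4-acetamidobenzenesulfonyl azide, CC(=O)Nc1ccc(cc1)S(=O)(=O)N=[N+]=[N-]
Why: Regitz diazo transfer onto the doubly activated methylene should give the diazomalonate under conditions too mild to isomerise the Z-alkene.

Step 6
Reactants: 6 (Z)-3-[4-(benzyloxy)-3-bromo-5-methoxyphenyl]prop-2-en-1-yl methyl 2-diazomalonate
Product: 7 methyl (1S,5R,6R)-6-[4-(benzyloxy)-3-bromo-5-methoxyphenyl]-2-oxo-3-oxabicyclo[3.1.0]hexane-1-carboxylate (aryl endo, cis to the lactone CH2)
Conditions: Cu(MeCN)4PF6 (5 mol %), (S,S)-tBu-box (6 mol %), CH2Cl2, 40 °C, slow addition of 6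
Reagents that add atoms: none
Why: Intramolecular cyclopropanation by a copper carbene is concerted and stereospecific, so the Z geometry should become the endo aryl group, while the C2-symmetric bisoxazoline ligand selects the alkene face and should set C1, C5 and C6 as (1S,5R,6R).

Step 7
Reactants: 7 methyl (1S,5R,6R)-6-[4-(benzyloxy)-3-bromo-5-methoxyphenyl]-2-oxo-3-oxabicyclo[3.1.0]hexane-1-carboxylate
Product: 8 methyl (1R,5R,6S)-6-[4-(benzyloxy)-3-bromo-5-methoxyphenyl]-2-oxo-3,7-dioxabicyclo[3.3.0]octane-1-carboxylate (aryl exo)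
Conditions: (CH2O)n (5 equiv), Sn(OTf)2 (10 mol %), 4 Å MS, ClCH2CH2Cl, rt to 45 °C
Reagents that add atoms: formaldehyde (supplied as paraformaldehyde), C=O
Why: The Lewis acid chelates the lactone and ester carbonyls on C1 and polarises the C1–C6 bond; the oxygen of formaldehyde attacks the benzylic donor carbon C6 from the face opposite the departing C1 (SN2-like, inversion), giving a tin enolate tethered to an O-alkylated formaldehyde oxocarbenium ion, and the enolate carbon C1 then closes onto the CH2 carbon, so the O–CH(Ar) bond and the CH2–C1 bond arise in one operation. The closest known reaction type is the Lewis-acid-catalysed formal [3+2] annulation of aryl cyclopropane-1,1-diesters with aldehydes to give tetrahydrofurans. The one ring closed, the bromoaryl-bearing tetrahydrofuran, forms by a 5-(enolexo)-endo-trig aldol-type attack on the oxocarbenium ion, and it can only be cis-fused to the lactone because C1 and C6 both hang from C5. The new stereocentre C6 is controlled by stereospecific inversion, which turns the endo aryl of 7 (from the Z-alkene) into the exo aryl (6S) of 8, while C1 keeps its configuration relative to C5 from step 6. The step needs cleavage of the C1–C6 bond only and capture before the cyclopropane ionises reversibly; the gem-diacceptor and aryl-donor pattern makes C1–C6 the only activated bond, and excess monomeric formaldehyde should secure fast capture.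

Step 8
Reactants: 8 methyl (1R,5R,6S)-6-[4-(benzyloxy)-3-bromo-5-methoxyphenyl]-2-oxo-3,7-dioxabicyclo[3.3.0]octane-1-carboxylate
Product: 10 (1R,5R,6S)-6-[4-(benzyloxy)-3-bromo-5-methoxyphenyl]-3,7-dioxabicyclo[3.3.0]octan-2-one, via lithium carboxylate 9 (not isolated)
Conditions: LiCl, H2O, DMSO, 140 °C
Reagents that add atoms: none
Why: Krapcho dealkoxycarbonylation: chloride demethylates the ester by SN2, the carboxylate beta to the lactone carbonyl loses CO2, and protonation of the lactone enolate can only give the cis-fused bicycle, so C1 follows C5.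

Step 9
Reactants: 10 (1R,5R,6S)-6-[4-(benzyloxy)-3-bromo-5-methoxyphenyl]-3,7-dioxabicyclo[3.3.0]octan-2-one
Product: 11 (1R,5R,6S)-6-[4-(benzyloxy)-3-bromo-5-methoxyphenyl]-3,7-dioxabicyclo[3.3.0]octan-2-ol (lactol, mixture of anomers)
Conditions: i-Bu2AlH (1.1 equiv), CH2Cl2, −78 °C
Reagents that add atoms: none
Why: Partial reduction of the γ-lactone stops at the tetrahedral aluminate at low temperature and should give the lactol with the aryl bromide intact.

Step 10
Reactants: 11 the lactol; 12 1-(benzyloxy)-4-bromo-2-methoxybenzene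
Product: 14 (RS)-[4-(benzyloxy)-3-methoxyphenyl][(3R,4R,5S)-5-[4-(benzyloxy)-3-bromo-5-methoxyphenyl]-4-(hydroxymethyl)tetrahydrofuran-3-yl]methanol, via arylmagnesium bromide 13 (not isolated)
Conditions: 12, Mg, THF, rt; then 11, THF, 0 °C to rt (3 equiv of 13); aq. NH4Cl
Reagents that add atoms: none
Why: Grignard addition to the open hydroxy-aldehyde form of the lactol should give the diol; magnesium does not exchange with the aryl bromide of 11, and the configuration of the new carbinol is irrelevant because it is ionised in step 11.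

Step 11
Reactants: 14 the diol
Product: 15 (1S,3aR,4S,6aR)-1-[4-(benzyloxy)-3-methoxyphenyl]-4-[4-(benzyloxy)-3-bromo-5-methoxyphenyl]tetrahydro-1H,3H-furo[3,4-c]furan
Conditions: 10-camphorsulfonic acid (10 mol %), CH2Cl2, 0 °C
Reagents that add atoms: none
Why: Acid-catalysed SN1 cycloetherification: the para-benzyloxybenzylic alcohol ionises to a stabilised cation that the cis CH2OH captures in a 5-exo-trig closure with the aryl on the convex face, which should set the 1S centre (aryl exo) as in the natural furofurans.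

Step 12
Reactants: 15 the bromo furofuran
Product: 16 2-[2-(benzyloxy)-5-[(1S,3aR,4S,6aR)-4-[4-(benzyloxy)-3-methoxyphenyl]tetrahydro-1H,3H-furo[3,4-c]furan-1-yl]-3-methoxyphenyl]-4,4,5,5-tetramethyl-1,3,2-dioxaborolane
Conditions: B2pin2, Pd(dppf)Cl2 (5 mol %), KOAc, 1,4-dioxane, 90 °C
Reagents that add atoms: bis(pinacolato)diboron, CC1(C)OB(OC1(C)C)B1OC(C)(C)C(C)(C)O1
Why: Miyaura borylation (oxidative addition to zerovalent palladium, acetate-assisted transmetalation, reductive elimination) should convert the aryl bromide into the pinacol boronate, the weak base preventing biaryl homocoupling.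

Step 13
Reactants: 17 3-bromo-4,5-dihydroxybenzaldehyde
Product: 18 3,4-bis(benzyloxy)-5-bromobenzaldehyde
Conditions: BnBr (2.5 equiv), K2CO3, DMF, 60 °C
Reagents that add atoms: benzyl bromide, BrCc1ccccc1
Why: Double Williamson etherification should protect the catechol so that no quinone methide can form from the dihydroflavonol later.

Step 14
Reactants: 19 1-[2,4-bis(benzyloxy)-6-hydroxyphenyl]ethan-1-one
Product: 20 1-[2,4-bis(benzyloxy)-6-(methoxymethoxy)phenyl]ethan-1-one
Conditions: NaH, MOMCl, DMF, 0 °C to rt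
Reagents that add atoms: chloromethyl methyl ether, COCCl
Why: Alkylation of the hydrogen-bonded phenoxide with the chloromethyl ether should mask the ortho phenol as an acid-labile acetal, which blocks premature cyclisation of the chalcone.

Step 15
Reactants: 18 3,4-bis(benzyloxy)-5-bromobenzaldehyde; 20 1-[2,4-bis(benzyloxy)-6-(methoxymethoxy)phenyl]ethan-1-one
Product: 21 (E)-1-[2,4-bis(benzyloxy)-6-(methoxymethoxy)phenyl]-3-[3,4-bis(benzyloxy)-5-bromophenyl]prop-2-en-1-one
Conditions: KOH, EtOH/THF, rt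
Reagents that add atoms: none
Why: Claisen–Schmidt condensation (aldol addition then E1cB dehydration) should give the thermodynamically favoured E-chalcone.

Step 16
Reactants: 21 the chalcone
Product: 22 [(2R,3S)-3-[3,4-bis(benzyloxy)-5-bromophenyl]oxiran-2-yl][2,4-bis(benzyloxy)-6-(methoxymethoxy)phenyl]methanone
Conditions: poly-L-leucine, urea–H2O2, DBU, THF, rt
Reagents that add atoms: urea–hydrogen peroxide, OO.NC(N)=O
Why: Juliá–Colonna epoxidation: the helical poly-L-leucine binds the hydroperoxide–enone adduct through its N-terminal NH groups and should deliver the (2R,3S)-trans-epoxide by Weitz–Scheffer addition to the E-enone.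

Step 17
Reactants: 22 the epoxy ketone
Product: 24 (2R,3R)-5,7-bis(benzyloxy)-2-[3,4-bis(benzyloxy)-5-bromophenyl]-3-hydroxychroman-4-one, via phenol epoxide 23 (not isolated)
Conditions: conc. HCl, MeOH/THF, 55 °C
Reagents that add atoms: none
Why: Acid removes the methoxymethyl acetal and the freed phenol opens the protonated epoxide at the benzylic carbon (6-endo-tet, inversion) while the alpha carbon keeps its configuration, which should give the 2,3-trans (2R,3R)-dihydroflavonol.

Step 18
Reactants: 16 the furofuran boronate; 24 the bromo dihydroflavonol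
Product: 25 (2R,3R)-5,7-bis(benzyloxy)-2-[3,4-bis(benzyloxy)-5-[2-(benzyloxy)-5-[(1S,3aR,4S,6aR)-4-[4-(benzyloxy)-3-methoxyphenyl]tetrahydro-1H,3H-furo[3,4-c]furan-1-yl]-3-methoxyphenyl]phenyl]-3-hydroxychroman-4-one
Conditions: Pd(OAc)2 (5 mol %), SPhos (10 mol %), K3PO4 (aq.), THF, 40 °C, degassed
Reagents that add atoms: none
Why: Suzuki–Miyaura coupling with a bulky dialkylbiarylphosphine should form the di-ortho-oxygenated biaryl near room temperature, mild enough for the fully O-benzylated dihydroflavonol (no free phenol, hence no quinone-methide ring opening) to keep C2 and C3.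

Step 19
Reactants: 25 the hexabenzyl ether
Product: 26 (2R,3R)-2-[3,4-dihydroxy-5-[2-hydroxy-5-[(1S,3aR,4S,6aR)-4-(4-hydroxy-3-methoxyphenyl)tetrahydro-1H,3H-furo[3,4-c]furan-1-yl]-3-methoxyphenyl]phenyl]-3,5,7-trihydroxychroman-4-one (target)
Conditions: H2 (1 atm), Pd/C (10 %), EtOAc/MeOH, rt
Reagents that add atoms: none
Why: Hydrogenolysis of the six aryl benzyl ethers over palladium on carbon is much faster than cleavage of the dialkyl benzylic C–O bonds of the furofuran and of C2 of the chromanone, so stopping at the uptake of six equivalents of hydrogen should give the target.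

**Compound list**

1 | 5-bromovanillin (3-bromo-4-hydroxy-5-methoxybenzaldehyde) | COc1cc(C=O)cc(Br)c1O | starting material
2 | 4-(benzyloxy)-3-bromo-5-methoxybenzaldehyde | COc1cc(C=O)cc(Br)c1OCc1ccccc1 | intermediate
3 | methyl (Z)-3-[4-(benzyloxy)-3-bromo-5-methoxyphenyl]prop-2-enoate | COC(=O)/C=C\c1cc(OC)c(OCc2ccccc2)c(Br)c1 | intermediate
4 | (Z)-3-[4-(benzyloxy)-3-bromo-5-methoxyphenyl]prop-2-en-1-ol | OC/C=C\c1cc(OC)c(OCc2ccccc2)c(Br)c1 | intermediate
5 | (Z)-3-[4-(benzyloxy)-3-bromo-5-methoxyphenyl]prop-2-en-1-yl methyl malonate | COC(=O)CC(=O)OC/C=C\c1cc(OC)c(OCc2ccccc2)c(Br)c1 | intermediate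
6 | (Z)-3-[4-(benzyloxy)-3-bromo-5-methoxyphenyl]prop-2-en-1-yl methyl 2-diazomalonate | COC(=O)C(=[N+]=[N-])C(=O)OC/C=C\c1cc(OC)c(OCc2ccccc2)c(Br)c1 | intermediate
7 | methyl (1S,5R,6R)-6-[4-(benzyloxy)-3-bromo-5-methoxyphenyl]-2-oxo-3-oxabicyclo[3.1.0]hexane-1-carboxylate | COC(=O)[C@@]12C(=O)OC[C@@H]1[C@@H]2c1cc(OC)c(OCc2ccccc2)c(Br)c1 | intermediate
8 | methyl (1R,5R,6S)-6-[4-(benzyloxy)-3-bromo-5-methoxyphenyl]-2-oxo-3,7-dioxabicyclo[3.3.0]octane-1-carboxylate | O=C1OC[C@H]2[C@]1(C(=O)OC)CO[C@@H]2c1cc(OC)c(OCc2ccccc2)c(Br)c1 | intermediate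
9 | lithium (1R,5R,6S)-6-[4-(benzyloxy)-3-bromo-5-methoxyphenyl]-2-oxo-3,7-dioxabicyclo[3.3.0]octane-1-carboxylate | O=C1OC[C@H]2[C@]1(C([O-])=O)CO[C@@H]2c1cc(OC)c(OCc2ccccc2)c(Br)c1.[Li+] | intermediate
10 | (1R,5R,6S)-6-[4-(benzyloxy)-3-bromo-5-methoxyphenyl]-3,7-dioxabicyclo[3.3.0]octan-2-one | O=C1OC[C@H]2[C@@H]1CO[C@@H]2c1cc(OC)c(OCc2ccccc2)c(Br)c1 | intermediate
11 | (1R,5R,6S)-6-[4-(benzyloxy)-3-bromo-5-methoxyphenyl]-3,7-dioxabicyclo[3.3.0]octan-2-ol (anomer mixture) | OC1OC[C@H]2[C@@H]1CO[C@@H]2c1cc(OC)c(OCc2ccccc2)c(Br)c1 | intermediate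
12 | 1-(benzyloxy)-4-bromo-2-methoxybenzene | COc1cc(Br)ccc1OCc1ccccc1 | starting material
13 | [4-(benzyloxy)-3-methoxyphenyl]magnesium bromide | COc1cc([Mg]Br)ccc1OCc1ccccc1 | intermediate
14 | (RS)-[4-(benzyloxy)-3-methoxyphenyl][(3R,4R,5S)-5-[4-(benzyloxy)-3-bromo-5-methoxyphenyl]-4-(hydroxymethyl)tetrahydrofuran-3-yl]methanol | OC[C@H]1[C@@H](C(O)c2ccc(OCc3ccccc3)c(OC)c2)CO[C@@H]1c1cc(OC)c(OCc2ccccc2)c(Br)c1 | intermediate
15 | (1S,3aR,4S,6aR)-1-[4-(benzyloxy)-3-methoxyphenyl]-4-[4-(benzyloxy)-3-bromo-5-methoxyphenyl]tetrahydro-1H,3H-furo[3,4-c]furan | COc1cc([C@H]2OC[C@H]3[C@@H]2CO[C@@H]3c2cc(OC)c(OCc4ccccc4)c(Br)c2)ccc1OCc1ccccc1 | intermediate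
16 | pinacol boronate of 15 (Bpin in place of Br) | COc1cc([C@H]2OC[C@H]3[C@@H]2CO[C@@H]3c2cc(OC)c(OCc4ccccc4)c(B4OC(C)(C)C(C)(C)O4)c2)ccc1OCc1ccccc1 | intermediate
17 | 3-bromo-4,5-dihydroxybenzaldehyde | O=Cc1cc(O)c(O)c(Br)c1 | starting material
18 | 3,4-bis(benzyloxy)-5-bromobenzaldehyde | O=Cc1cc(Br)c(OCc2ccccc2)c(OCc2ccccc2)c1 | intermediate
19 | 1-[2,4-bis(benzyloxy)-6-hydroxyphenyl]ethan-1-one | CC(=O)c1c(O)cc(OCc2ccccc2)cc1OCc1ccccc1 | starting material
20 | 1-[2,4-bis(benzyloxy)-6-(methoxymethoxy)phenyl]ethan-1-one | CC(=O)c1c(OCOC)cc(OCc2ccccc2)cc1OCc1ccccc1 | intermediate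
21 | (E)-1-[2,4-bis(benzyloxy)-6-(methoxymethoxy)phenyl]-3-[3,4-bis(benzyloxy)-5-bromophenyl]prop-2-en-1-one | COCOc1cc(OCc2ccccc2)cc(OCc2ccccc2)c1C(=O)/C=C/c1cc(Br)c(OCc2ccccc2)c(OCc2ccccc2)c1 | intermediate
22 | [(2R,3S)-3-[3,4-bis(benzyloxy)-5-bromophenyl]oxiran-2-yl][2,4-bis(benzyloxy)-6-(methoxymethoxy)phenyl]methanone | COCOc1cc(OCc2ccccc2)cc(OCc2ccccc2)c1C(=O)[C@@H]1O[C@H]1c1cc(Br)c(OCc2ccccc2)c(OCc2ccccc2)c1 | intermediate
23 | [(2R,3S)-3-[3,4-bis(benzyloxy)-5-bromophenyl]oxiran-2-yl][2,4-bis(benzyloxy)-6-hydroxyphenyl]methanone | Oc1cc(OCc2ccccc2)cc(OCc2ccccc2)c1C(=O)[C@@H]1O[C@H]1c1cc(Br)c(OCc2ccccc2)c(OCc2ccccc2)c1 | intermediate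
24 | (2R,3R)-5,7-bis(benzyloxy)-2-[3,4-bis(benzyloxy)-5-bromophenyl]-3-hydroxychroman-4-one | c1ccccc1COc1c(Br)cc(cc1OCc1ccccc1)[C@H]1Oc2cc(OCc3ccccc3)cc(OCc3ccccc3)c2C(=O)[C@@H]1O | intermediate
25 | hexa-O-benzyl ether of the target | COc1cc([C@H]2OC[C@H]3[C@@H]2CO[C@@H]3c2cc(OC)c(OCc4ccccc4)c(-c3cc([C@H]4Oc5cc(OCc6ccccc6)cc(OCc6ccccc6)c5C(=O)[C@@H]4O)cc(OCc4ccccc4)c3OCc3ccccc3)c2)ccc1OCc1ccccc1 | intermediate
26 | (2R,3R)-2-[3,4-dihydroxy-5-[2-hydroxy-5-[(1S,3aR,4S,6aR)-4-(4-hydroxy-3-methoxyphenyl)tetrahydro-1H,3H-furo[3,4-c]furan-1-yl]-3-methoxyphenyl]phenyl]-3,5,7-trihydroxychroman-4-one | COc1cc([C@H]2OC[C@H]3[C@@H]2CO[C@@H]3c2cc(OC)c(O)c(-c3cc([C@H]4Oc5cc(O)cc(O)c5C(=O)[C@@H]4O)cc(O)c3O)c2)ccc1O | target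

**Count.** Total steps: 19. Longest linear sequence: 14 (steps 1–12, 18, 19).

**Steps most likely to fail**

Step 7. The cyclopropane may ionise reversibly and lose its stereochemical information before formaldehyde is captured, or formaldehyde may oligomerise on the Lewis acid so that no monomeric aldehyde captures the ring-opened intermediate. The fallback sets out from 7 and splits the annulation into two known operations. Lewis-acid-catalysed SN2 ring opening of the cyclopropane with water (Sc(OTf)3, H2O, THF) should give, with inversion at the benzylic carbon, methyl (3RS,4R)-4-[(S)-[4-(benzyloxy)-3-bromo-5-methoxyphenyl](hydroxy)methyl]-2-oxotetrahydrofuran-3-carboxylate F1. Treatment of this alcohol with paraformaldehyde and BF3·OEt2 in CH2Cl2 at 0 °C should form the hemiacetal oxocarbenium ion, which the enol of the alpha-methoxycarbonyl lactone captures intramolecularly (Prins/Mannich-type C-alkylation, cis-fusion enforced by the tether). The fallback comes back to the route at 8.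

Step 6. The copper carbene may give insufficient facial selectivity, or may be diverted into carbene dimerisation and benzylic C–H insertion. The fallback sets out from 4. Acetylation (Ac2O, pyridine) gives (Z)-3-[4-(benzyloxy)-3-bromo-5-methoxyphenyl]prop-2-en-1-yl acetate F2. Intermolecular, stereospecific asymmetric cyclopropanation of this Z-alkene with dimethyl diazomalonate under monovalent copper and a side-arm-modified bisoxazoline ligand (a catalyst class established for cis-olefins and malonate carbenes) should give dimethyl (2R,3R)-3-(acetoxymethyl)-2-[4-(benzyloxy)-3-bromo-5-methoxyphenyl]cyclopropane-1,1-dicarboxylate F3. K2CO3 in MeOH then removes the acetate, and the freed CH2OH lactonises onto the cis ester. The fallback comes back to the route at 7.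

Step 18. The aqueous base may open the chromanone ring by E1cB at C3 and so scramble C2 and C3, or the hindered boronate may protodeboronate faster than it transmetalates. The fallback sets out from 15. Stannylation (Bu3SnSnBu3, Pd(PPh3)4, toluene, 100 °C) gives tributyl[2-(benzyloxy)-5-[(1S,3aR,4S,6aR)-4-[4-(benzyloxy)-3-methoxyphenyl]tetrahydro-1H,3H-furo[3,4-c]furan-1-yl]-3-methoxyphenyl]stannane F4. This is joined to 24 by a base-free Stille coupling (Pd(PPh3)4, copper thiophene-2-carboxylate, NMP, rt). The fallback comes back to the route at 25.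

**Further compounds**

F1 | step 7 | methyl (3RS,4R)-4-[(S)-[4-(benzyloxy)-3-bromo-5-methoxyphenyl](hydroxy)methyl]-2-oxotetrahydrofuran-3-carboxylate | COC(=O)C1C(=O)OC[C@@H]1[C@H](O)c1cc(OC)c(OCc2ccccc2)c(Br)c1
F2 | step 6 | (Z)-3-[4-(benzyloxy)-3-bromo-5-methoxyphenyl]prop-2-en-1-yl acetate | CC(=O)OC/C=C\c1cc(OC)c(OCc2ccccc2)c(Br)c1
F3 | step 6 | dimethyl (2R,3R)-3-(acetoxymethyl)-2-[4-(benzyloxy)-3-bromo-5-methoxyphenyl]cyclopropane-1,1-dicarboxylate | COC(=O)C1(C(=O)OC)[C@H](COC(C)=O)[C@@H]1c1cc(OC)c(OCc2ccccc2)c(Br)c1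
F4 | step 18 | tributyl[2-(benzyloxy)-5-[(1S,3aR,4S,6aR)-4-[4-(benzyloxy)-3-methoxyphenyl]tetrahydro-1H,3H-furo[3,4-c]furan-1-yl]-3-methoxyphenyl]stannane | COc1cc([C@H]2OC[C@H]3[C@@H]2CO[C@@H]3c2cc(OC)c(OCc4ccccc4)c([Sn](CCCC)(CCCC)CCCC)c2)ccc1OCc1ccccc1
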